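Start from the alpha and delta runs, which look nearly the same: both hold 0.20 M of X and 1 M of E, but delta has about half the Q of alpha. At its last reading, 80.0 s, alpha shows L 35.2%. Delta, read later at 2.50 min, shows L 21.6%, which is less, although it has used more of its X, with 30.8% left against 36.2%.

| flask | X | Q | E | remark | time |
|---|---|---|---|---|---|
| alpha | 0.20 M | 0.21 M | 1 M | run made earlier |  |
| delta | 0.20 M | 0.10 M | 1 M | run made earlier |  |
| theta | 0.20 M | 0.42 M | 1 M | run made earlier |  |
| ash | 0.20 M | 0.210 M | 1.00 M | everything together at the start | 2.0 min |
| birch | 0.20 M (fed, over 1.5 min) | 0.210 M | 1.00 M | all else is in the flask from the start; the feed brings no volume worth counting | 2.0 min |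
| cedar | 0.20 M | 0.210 M (fed, over 1.5 min) | 1.00 M | all else is in the flask from the start; the feed brings no volume worth counting | 2.0 min |

alpha run (percent of the X charged)

| time / s | L / % | X / % |
|---|---|---|
| 10.0 | 13.6 | 77.0 |
| 20.0 | 21.9 | 64.6 |
| 40.0 | 31.1 | 48.3 |
| 80.0 | 35.2 | 36.2 |

delta run (percent of the X charged)

| time / min | L / % | X / % |
|---|---|---|
| 0.500 | 13.9 | 66.5 |
| 1.00 | 18.2 | 48.5 |
| 1.33 | 18.7 | 42.4 |
| 2.00 | 20.5 | 34.4 |
| 2.50 | 21.6 | 30.8 |

theta run (percent of the X charged)

| time / min | L / % | X / % |
|---|---|---|
| 0.200 | 29.1 | 61.3 |
| 0.667 | 51.5 | 33.2 |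
| 1.00 | 57.8 | 24.9 |
| 1.50 | 63.5 | 20.6 |
| 2.50 | 61.7 | 17.9 |

(readings scatter by 1 percentage point)

- percentages count the X that a species holds: one G counts as two
- steps thought possible: X + Q <-> L; E + Q <-> J; 2 X -> G

- the flask that comes out highest in amount of L, in percent of the X charged, or "all alike" when all lie within 1.5 percentage points (ash / birch / cedar / all alike)
- L at the end, in percent of the X charged, ash
- L at the end, in percent of the X charged, birch
- L at the end, in percent of the X charged, cedar

To see why the two runs part, divide the X gone at the first reading of each run. What is not in L stands in G, so alpha gives 1.45 of L for each X in G, and delta gives 0.709. Delta ends lower because a lost X reaches L less often there. Theta, with 0.42 M of Q, gives 3.03.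

L forms as [X][Q] and G as [X]², so this ratio should follow [Q]/[X]. Multiply each ratio by the mean [X] up to that reading and divide by the charged [Q]. Alpha reads 1.22, delta 1.18 and theta 1.16. Their mean, 1.19, is the split number, the L formed per X sent to G for each unit of charged [Q] over mean [X], an apparent selectivity factor, counted on charged [Q] and not on the [Q] that stands free; it is a reading and carries the scatter of 1 percentage point.

My own reckoning for the new flasks starts with ash, which begins at a split of 1.25. At mid-feed, birch has half its X in, and with [Q] taken at its charge the split is 2.50. Cedar at mid-feed, with half its Q in and [X] taken at its charge, has 0.624. So I put cedar at the bottom and birch near ash, held back by X fed late.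

The forecast says 36.5% for ash, 22.5% for birch and 27% for cedar, with ash highest, on the ground that in birch “Q burns away on E before X arrives”. Mine differs from it in placing birch above cedar.

    X + Q ⇌ L (K = 21.0 /M, k = 0.120 /M/s)
    E + Q ⇌ J (K = 0.860 /M, k = 0.140 /M/s)
    2 X → G (k = 0.0280 /M/s)

The flasks give 39.1% in ash, 37.1% in birch and 27.9% in cedar, so ash comes highest. Birch still holds X 41.1% at 2.00 min. My mid-feed split for cedar was 0.624, and at 2.00 min cedar stands at 0.616 of L per X in G. The neighbour of cedar charged with 0.52 M of Q reckons the same way to 1.54, and at 2.00 min it stands at 1.46.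

All runs come from a simulation with constants of no real substance, noise included.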